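A direct plan would buy both benzene rings and would join them at the ether oxygen by SNAr, after a short oxygenation sequence on ring B.
2-Fluoro-5-methoxybenzaldehyde A1 would be masked as 2-(2-fluoro-5-methoxyphenyl)-1,3-dioxolane A2, borylated next to fluorine to the pinacol boronate A3, oxidized to the phenol A4 and unmasked to 2-fluoro-3-hydroxy-5-methoxybenzaldehyde A5.
Prenylation of A5 would give 2-fluoro-5-methoxy-3-[(3-methylbut-2-en-1-yl)oxy]benzaldehyde A6, methyl 2,6-dihydroxy-4-methylbenzoate A7 would displace its fluoride to give methyl 2-{2-formyl-4-methoxy-6-[(3-methylbut-2-en-1-yl)oxy]phenoxy}-6-hydroxy-4-methylbenzoate A8, and NaBH4 would reduce A8 to the target.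
The weakest step would be the ether-forming substitution of A6 by A7 to A8: a hindered, hydrogen-bonded phenoxide would have to displace a fluoride that carries a para methoxy and an ortho alkoxy group and is activated by one formyl group only, in hot base on the most advanced material, with double arylation of A7 and loss of aldehyde or ester as likely failures.
The second would be the C–H oxygenation of A2 through A3 to A4, whose regiochemistry would rest only on a steric preference between two neighbouring C–H bonds (ortho to F versus ortho to OMe).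
The third would be the acetal that is put on A1 and taken off on the way to A5: two of five steps and a three-stage one-pot would add one hydroxyl group.

**Plan of the new route**
Ring A is not bought but made last: after removal of a benzylic methyl carbonate, the retrosynthesis cuts C1–C2 and C5–C6 of ring A into an aryl alkynyl ether ester ArO–C≡C–CO2Me (C6, C1 and the ester) and the vinylketene silyl acetal of methyl 3-methylbut-2-enoate (C2–C5 with the C4 methyl; its ester carbon becomes the phenolic C2).
The feature that allows this is the pattern of ring A: the ester carbon C1 lies between C2–OH and C6–OAr and the methyl at C4 is meta to both oxygens, which is what a polarized [4+2] of a 1,1-dioxygenated diene with a β-oxygenated ynoate delivers.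
The ether oxygen is bought on ring B as a phenol, and its bond to C6 is made while C6 is still a vinylic and then an sp carbon (phenol plus trichloroethylene), where the two ortho groups of ring B cost nothing.
Ring B is an arene whose three oxygens are fixed by ortho relationships: a bromide ortho to a phenol is exchanged for OH, and the catechol dianion is prenylated at the oxygen remote from the formyl group.
So no SNAr on a deactivated fluoroarene, no C–H borylation, no acetal on and off, and no hydride reduction of a diaryl ether aldehyde occur; the aldehyde is reduced before the two rings exist together.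

Key step: step 7

Remark: 3-bromo-2-hydroxy-5-methoxybenzaldehyde (1) is assumed to be purchased; it is otherwise the ortho-bromination product of 2-hydroxy-5-methoxybenzaldehyde.
Remark: the target has no stereocentre; the only stereochemical items are the E geometry of the two dichlorovinyl ethers and a transient racemic ketal carbon in the cycloadduct of the key step.

Step 1
Reactants: 1 3-bromo-2-hydroxy-5-methoxybenzaldehyde
Product: 2 2,3-dihydroxy-5-methoxybenzaldehyde
Conditions: NaOH (6 equiv), CuSO4·5H2O (10 mol%), H2O, reflux, N2; then HCl to pH 2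
Reagents that add atoms: sodium hydroxide, [Na+].[OH-]
Why: Ullmann-type copper-mediated hydroxylation of an aryl bromide ortho to a phenoxide, the reaction that turns 5-halovanillins into 5-hydroxyvanillin, should work because the ionized phenol assists copper and shields the aldehyde from Cannizzaro chemistry, while exclusion of air protects the catechol; no stereocentre is formed.

Step 2
Reactants: 2 2,3-dihydroxy-5-methoxybenzaldehyde; 3 1-bromo-3-methylbut-2-ene (prenyl bromide)
Product: 4 2-hydroxy-5-methoxy-3-[(3-methylbut-2-en-1-yl)oxy]benzaldehyde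
Conditions: NaH (2.2 equiv), DMSO, rt; then prenyl bromide (1.0 equiv), rt; aq HCl
Reagents that add atoms: prenyl bromide (3), CC(C)=CCBr
Why: Williamson ether synthesis on the catechol dianion, in which the 2-oxide is delocalized into the formyl group and held in a sodium chelate, so that the SN2 attack on the primary allylic bromide comes from the 3-oxide, as is known for dianions of 2,3-dihydroxybenzaldehydes, and one equivalent of bromide limits double alkylation.

Step 3
Reactants: 4 2-hydroxy-5-methoxy-3-[(3-methylbut-2-en-1-yl)oxy]benzaldehyde; 5 trichloroethylene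
Product: 6 2-{[(E)-1,2-dichloroethenyl]oxy}-5-methoxy-3-[(3-methylbut-2-en-1-yl)oxy]benzaldehyde
Conditions: trichloroethylene (2 equiv), K2CO3 (3 equiv), DMF, 70 °C
Reagents that add atoms: trichloroethylene (5), ClC=C(Cl)Cl
Why: Base turns trichloroethylene into dichloroacetylene, to which the phenoxide adds with trans protonation (net vinylic substitution), which sets the E geometry of the 1,2-dichlorovinyl ether; the crowded phenol oxygen meets a rod-shaped sp carbon, and the non-enolizable aldehyde and the prenyl ether are inert to K2CO3.

Step 4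
Reactants: 6 2-{[(E)-1,2-dichloroethenyl]oxy}-5-methoxy-3-[(3-methylbut-2-en-1-yl)oxy]benzaldehyde
Product: 7 (2-{[(E)-1,2-dichloroethenyl]oxy}-5-methoxy-3-[(3-methylbut-2-en-1-yl)oxy]phenyl)methanol
Conditions: NaBH4 (0.6 equiv), MeOH/THF, 0 °C; aq NH4Cl
Reagents that add atoms: none
Why: Chemoselective borohydride reduction of the aryl aldehyde, which leaves the dichlorovinyl ether and the alkene alone and removes the one group that would not survive butyllithium.

Step 5
Reactants: 7 (2-{[(E)-1,2-dichloroethenyl]oxy}-5-methoxy-3-[(3-methylbut-2-en-1-yl)oxy]phenyl)methanol; 8 methyl chloroformate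
Product: 10 methyl 3-{4-methoxy-2-{[(methoxycarbonyl)oxy]methyl}-6-[(3-methylbut-2-en-1-yl)oxy]phenoxy}prop-2-ynoate, via dilithio alkoxide acetylide 9 (not isolated)
Conditions: n-BuLi (3.2 equiv), THF, −78 to −40 °C; then ClCO2Me (2.6 equiv), −78 to 0 °C; aq NaHCO3; quick filtration through neutral alumina
Reagents that add atoms: methyl chloroformate (8), COC(=O)Cl
Why: Alkynyl ether synthesis from a 1,2-dichlorovinyl ether, in which butyllithium first forms the lithium alkoxide, then dehydrochlorinates the vinyl ether and exchanges the remaining chlorine for lithium, after which methyl chloroformate acylates both the acetylide carbon and the alkoxide oxygen, so that the ynoate arises together with a methyl carbonate that masks the benzylic alcohol until the last step.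

Step 6
Reactants: 11 methyl 3-methylbut-2-enoate
Product: 12 1-methoxy-3-methyl-1-[(trimethylsilyl)oxy]buta-1,3-diene (mixture of geometric isomers at C1=C2)
Conditions: LiN(i-Pr)2 (1.1 equiv), THF, −78 °C; then Me3SiCl (1.2 equiv), −78 °C to rt; distillation
Reagents that add atoms: chlorotrimethylsilane, C[Si](C)(C)Cl
Why: Deprotonation of a γ-methyl group gives the extended enolate, which chlorotrimethylsilane traps on oxygen as the vinylketene silyl acetal (standard dienolate O-silylation); the geometry at the acetal double bond is immaterial because that carbon becomes sp3 and then the phenolic carbon.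

Step 7
Reactants: 10 methyl 3-{4-methoxy-2-{[(methoxycarbonyl)oxy]methyl}-6-[(3-methylbut-2-en-1-yl)oxy]phenoxy}prop-2-ynoate; 12 1-methoxy-3-methyl-1-[(trimethylsilyl)oxy]buta-1,3-diene
Product: 15 methyl 2-hydroxy-6-{2-(hydroxymethyl)-4-methoxy-6-[(3-methylbut-2-en-1-yl)oxy]phenoxy}-4-methylbenzoate, via silyl ketal cycloadduct 13 (not isolated), via benzylic carbonate 14 (not isolated)
Conditions: 12 (2.5 equiv), toluene, 90 °C, N2; concentrate; then K2CO3 (0.5 equiv), MeOH, rt; aq NH4Cl
Reagents that add atoms: 1-methoxy-3-methyl-1-[(trimethylsilyl)oxy]buta-1,3-diene (12), COC(O[Si](C)(C)C)=CC(C)=C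
Why: Proposed new method: the mechanism should be a polarity-matched, strongly asynchronous [4+2] cycloaddition in which the nucleophilic C4 terminus of vinylketene acetal 12 bonds to the aryloxy-bearing β-carbon of ynoate 10 and the acetal carbon C1 to the ester-bearing α-carbon, so that ring A closes in the Diels–Alder mode as the cyclohexa-1,4-diene 13 (in the stepwise limit a vinylogous Mukaiyama–Michael addition followed by 6-exo-trig attack of the allenoate carbon on the oxocarbenium ion, with the same outcome). The closest known reaction type is the Diels–Alder/aromatization of 1-alkoxy-1-silyloxy-1,3-dienes with acetylenic esters such as methyl propiolate, which gives salicylates with the same ortho relation of ester and hydroxyl; what goes beyond it is the β-aryloxy group on the ynoate. That group should not stop the reaction, because in an alkyne the ester and the oxygen lone pair can conjugate with the two orthogonal π bonds, which leaves one π bond activated by the ester and by the σ-withdrawing oxygen. The selectivity needed is regiochemical and is secured by the substrate: only bonding of C4 to the β-carbon puts the developing negative charge next to the ester and the positive charge on the dioxygenated carbon, and this orientation places CO2Me between OH and OAr with the methyl meta to both. The one new stereocentre, the ketal carbon of 13, is formed racemic and needs no control, since methoxide removes silicon and the hemiketal collapses to the dienone tautomer of phenol 14 (basic methanol is chosen over acid or heat, which could expel trimethylsilanol and leave the methyl ether). The same reagent then cleaves the benzylic methyl carbonate of 14 by transesterification, while the hydrogen-bonded methyl salicylate (degenerate methanolysis), the prenyl ether and the diaryl ether are inert.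

**Compound list**
1 | 3-bromo-2-hydroxy-5-methoxybenzaldehyde | COc1cc(Br)c(O)c(C=O)c1 | starting material
2 | 2,3-dihydroxy-5-methoxybenzaldehyde | COc1cc(O)c(O)c(C=O)c1 | intermediate
3 | 1-bromo-3-methylbut-2-ene (prenyl bromide) | CC(C)=CCBr | starting material
4 | 2-hydroxy-5-methoxy-3-[(3-methylbut-2-en-1-yl)oxy]benzaldehyde | COc1cc(OCC=C(C)C)c(O)c(C=O)c1 | intermediate
5 | trichloroethylene | ClC=C(Cl)Cl | starting material
6 | 2-{[(E)-1,2-dichloroethenyl]oxy}-5-methoxy-3-[(3-methylbut-2-en-1-yl)oxy]benzaldehyde | COc1cc(OCC=C(C)C)c(O/C(Cl)=C\Cl)c(C=O)c1 | intermediate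
7 | (2-{[(E)-1,2-dichloroethenyl]oxy}-5-methoxy-3-[(3-methylbut-2-en-1-yl)oxy]phenyl)methanol | COc1cc(OCC=C(C)C)c(O/C(Cl)=C\Cl)c(CO)c1 | intermediate
8 | methyl chloroformate | COC(=O)Cl | starting material
9 | lithium {2-[(lithioethynyl)oxy]-5-methoxy-3-[(3-methylbut-2-en-1-yl)oxy]phenyl}methanolate | [Li]C#COc1c(CO[Li])cc(OC)cc1OCC=C(C)C | intermediate (not isolated)
10 | methyl 3-{4-methoxy-2-{[(methoxycarbonyl)oxy]methyl}-6-[(3-methylbut-2-en-1-yl)oxy]phenoxy}prop-2-ynoate | COC(=O)C#COc1c(COC(=O)OC)cc(OC)cc1OCC=C(C)C | intermediate
11 | methyl 3-methylbut-2-enoate | COC(=O)C=C(C)C | starting material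
12 | 1-methoxy-3-methyl-1-[(trimethylsilyl)oxy]buta-1,3-diene (mixture of geometric isomers at C1=C2) | COC(O[Si](C)(C)C)=CC(C)=C | intermediate
13 | methyl 6-methoxy-2-{4-methoxy-2-{[(methoxycarbonyl)oxy]methyl}-6-[(3-methylbut-2-en-1-yl)oxy]phenoxy}-4-methyl-6-[(trimethylsilyl)oxy]cyclohexa-1,4-diene-1-carboxylate (racemic at C6) | COC(=O)C1=C(Oc2c(COC(=O)OC)cc(OC)cc2OCC=C(C)C)CC(C)=CC1(OC)O[Si](C)(C)C | intermediate (not isolated)
14 | methyl 2-hydroxy-6-{4-methoxy-2-{[(methoxycarbonyl)oxy]methyl}-6-[(3-methylbut-2-en-1-yl)oxy]phenoxy}-4-methylbenzoate | COC(=O)c1c(O)cc(C)cc1Oc1c(COC(=O)OC)cc(OC)cc1OCC=C(C)C | intermediate (not isolated)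
15 | methyl 2-hydroxy-6-{2-(hydroxymethyl)-4-methoxy-6-[(3-methylbut-2-en-1-yl)oxy]phenoxy}-4-methylbenzoate | COC(=O)c1c(O)cc(C)cc1Oc1c(CO)cc(OC)cc1OCC=C(C)C | target

**Step count and risks**
Total steps: 7. Longest linear sequence: 6 (steps 1, 2, 3, 4, 5, 7); step 6 is a one-step side branch.

Steps most likely to fail:

- **Step 7 (proposed new method).** The cycloaddition may be too slow for a donor-substituted ynoate, so that decomposition of the diene, oligomerization of the ynoate or a thermal Claisen shift of the prenyl ether overtakes ring formation; the ketal may also collapse with loss of silanol to the methyl ether. The fallback uses known chemistry only and buys ring A instead of building it. It sets out from 4 and comes back at 15. Phenol 4 would be coupled by SNAr (K2CO3, DMF, 90 °C) with methyl 2,6-difluoro-4-methylbenzoate F1 (from the commercial acid, MeOH, cat. H2SO4), in which the ester activates both ortho fluorides and the first substitution deactivates the second. This would give methyl 2-fluoro-6-{2-formyl-4-methoxy-6-[(3-methylbut-2-en-1-yl)oxy]phenoxy}-4-methylbenzoate F2. NaBH4 would reduce the aldehyde to methyl 2-fluoro-6-{2-(hydroxymethyl)-4-methoxy-6-[(3-methylbut-2-en-1-yl)oxy]phenoxy}-4-methylbenzoate F3. The remaining fluoride would then be exchanged for hydroxyl with acetohydroxamic acid as a hydroxide surrogate (K2CO3, DMSO, 80 °C), a carbonate base that leaves the benzylic alcohol un-ionized and the hindered ester intact. SNAr by the hydroxamate oxygen would give methyl 2-[(acetylamino)oxy]-6-{2-(hydroxymethyl)-4-methoxy-6-[(3-methylbut-2-en-1-yl)oxy]phenoxy}-4-methylbenzoate F4, which would fragment in the flask by a Lossen-type rearrangement into methyl isocyanate and the phenoxide of 15.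

- **Step 5.** During the organolithium sequence the benzylic alkoxide may add to the transient chloroalkyne, the prenyl ether may be deprotonated and rearrange, or the push–pull ynoate may be hydrated on isolation. The fallback makes the triple bond last by elimination, so that no alkyllithium is used. It sets out from 4 and comes back at 10. Phenol 4 would be added to commercial methyl 3,3-dichloroprop-2-enoate (K2CO3, DMF; vinylic addition–elimination) to give methyl 3-chloro-3-{2-formyl-4-methoxy-6-[(3-methylbut-2-en-1-yl)oxy]phenoxy}prop-2-enoate F5 (E/Z mixture). NaBH4 at low temperature would give methyl 3-chloro-3-{2-(hydroxymethyl)-4-methoxy-6-[(3-methylbut-2-en-1-yl)oxy]phenoxy}prop-2-enoate F6. Methyl chloroformate and pyridine would give methyl 3-chloro-3-{4-methoxy-2-{[(methoxycarbonyl)oxy]methyl}-6-[(3-methylbut-2-en-1-yl)oxy]phenoxy}prop-2-enoate F7, and LiN(SiMe3)2 (THF, −78 °C) would dehydrochlorinate F7 to 10.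

- **Step 1.** In hot alkali the aryl bromide may turn over incompletely or be reduced, and the electron-rich catechol aldehyde may be oxidized or condensed. The fallback replaces copper-mediated substitution by C–B bond formation and oxidation. It sets out from 1 and comes back at 2. Miyaura borylation (B2pin2, PdCl2(dppf), KOAc, dioxane, 80 °C) would give 2-hydroxy-5-methoxy-3-(4,4,5,5-tetramethyl-1,3,2-dioxaborolan-2-yl)benzaldehyde F8. The C–B bond of F8 would be oxidized with N-methylmorpholine N-oxide (THF, reflux), a neutral oxidant chosen because alkaline peroxide would also cleave the salicylaldehyde by Dakin oxidation, to give 2.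

**Further compounds**
F1 | step 7 | methyl 2,6-difluoro-4-methylbenzoate | COC(=O)c1c(F)cc(C)cc1F
F2 | step 7 | methyl 2-fluoro-6-{2-formyl-4-methoxy-6-[(3-methylbut-2-en-1-yl)oxy]phenoxy}-4-methylbenzoate | COC(=O)c1c(F)cc(C)cc1Oc1c(C=O)cc(OC)cc1OCC=C(C)C
F3 | step 7 | methyl 2-fluoro-6-{2-(hydroxymethyl)-4-methoxy-6-[(3-methylbut-2-en-1-yl)oxy]phenoxy}-4-methylbenzoate | COC(=O)c1c(F)cc(C)cc1Oc1c(CO)cc(OC)cc1OCC=C(C)C
F4 | step 7 | methyl 2-[(acetylamino)oxy]-6-{2-(hydroxymethyl)-4-methoxy-6-[(3-methylbut-2-en-1-yl)oxy]phenoxy}-4-methylbenzoate | COC(=O)c1c(ONC(C)=O)cc(C)cc1Oc1c(CO)cc(OC)cc1OCC=C(C)C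
F5 | step 5 | methyl 3-chloro-3-{2-formyl-4-methoxy-6-[(3-methylbut-2-en-1-yl)oxy]phenoxy}prop-2-enoate (E/Z mixture) | COC(=O)C=C(Cl)Oc1c(C=O)cc(OC)cc1OCC=C(C)C
F6 | step 5 | methyl 3-chloro-3-{2-(hydroxymethyl)-4-methoxy-6-[(3-methylbut-2-en-1-yl)oxy]phenoxy}prop-2-enoate (E/Z mixture) | COC(=O)C=C(Cl)Oc1c(CO)cc(OC)cc1OCC=C(C)C
F7 | step 5 | methyl 3-chloro-3-{4-methoxy-2-{[(methoxycarbonyl)oxy]methyl}-6-[(3-methylbut-2-en-1-yl)oxy]phenoxy}prop-2-enoate (E/Z mixture) | COC(=O)C=C(Cl)Oc1c(COC(=O)OC)cc(OC)cc1OCC=C(C)C
F8 | step 1 | 2-hydroxy-5-methoxy-3-(4,4,5,5-tetramethyl-1,3,2-dioxaborolan-2-yl)benzaldehyde | COc1cc(B2OC(C)(C)C(C)(C)O2)c(O)c(C=O)c1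
A1 | direct plan | 2-fluoro-5-methoxybenzaldehyde | COc1ccc(F)c(C=O)c1
A2 | direct plan | 2-(2-fluoro-5-methoxyphenyl)-1,3-dioxolane | COc1ccc(F)c(C2OCCO2)c1
A3 | direct plan | 2-[3-(1,3-dioxolan-2-yl)-2-fluoro-5-methoxyphenyl]-4,4,5,5-tetramethyl-1,3,2-dioxaborolane | COc1cc(B2OC(C)(C)C(C)(C)O2)c(F)c(C2OCCO2)c1
A4 | direct plan | 3-(1,3-dioxolan-2-yl)-2-fluoro-5-methoxyphenol | COc1cc(O)c(F)c(C2OCCO2)c1
A5 | direct plan | 2-fluoro-3-hydroxy-5-methoxybenzaldehyde | COc1cc(O)c(F)c(C=O)c1
A6 | direct plan | 2-fluoro-5-methoxy-3-[(3-methylbut-2-en-1-yl)oxy]benzaldehyde | COc1cc(OCC=C(C)C)c(F)c(C=O)c1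
A7 | direct plan | methyl 2,6-dihydroxy-4-methylbenzoate | COC(=O)c1c(O)cc(C)cc1O
A8 | direct plan | methyl 2-{2-formyl-4-methoxy-6-[(3-methylbut-2-en-1-yl)oxy]phenoxy}-6-hydroxy-4-methylbenzoate | COC(=O)c1c(O)cc(C)cc1Oc1c(C=O)cc(OC)cc1OCC=C(C)C
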